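The route cuts the C1'–C2' bond between the side-chain methylene on ring carbon C5 and the first vinylic CH (cyclohexenone numbering, C1 = carbonyl). C1' lies β to the oxygenated ring carbon C4. At the ketone level, O=C4–C5=C1'H2 is therefore an s-cis-locked exocyclic enone. The (E)-C2'=C3'(CH3) unit is the retron of syn-methylmetalation of a terminal alkyne. In one pot, methylalumination of a C18 trienyne and copper-catalysed 1,4-addition to a 6-methylidene enone ketal (no side chain, no stereocentre) create the alkene geometry and the C–C bond. The labile C5 centre and C4 are then set together as cis-(4S,5S) by one dynamic kinetic asymmetric hydrogenation.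

Key step: step 5

Remark on the chemistry: atom labels C1–C6 and C1'–C16' in the comments are those of the target (C1 carbonyl, C2=C3 with CH3 on C3, C4 carbinol, C5 side-chain carbon). Compound names use their own locants.

Remark on the chemistry (assumption): the hand of the hydrogenation catalyst is assigned by analogy with 2,4,4-trimethylcyclohex-2-enone, whose carbonyl environment matches that of the coupled ketone. Should the sense of induction prove opposite, the mirror-image complex is used.

Step 1
Reactants: 1 4-methoxy-2-methylphenol
Product: 2 4,4-dimethoxy-2-methylcyclohexa-2,5-dien-1-one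
Conditions: PhI(OAc)2 (1.1 equiv), MeOH, 0 °C to rt
Reagents that add atoms: methanol, CO
Why: Hypervalent-iodine oxidative dearomatisation of a 4-alkoxyphenol: the phenoxenium-type intermediate is captured by methanol at the methoxy-bearing para carbon, which should give the quinone monoketal with the future C1 masked and the future C4 free as a ketone.

Step 2
Reactants: 2 4,4-dimethoxy-2-methylcyclohexa-2,5-dien-1-one
Product: 3 4,4-dimethoxy-2-methylcyclohex-2-en-1-one
Conditions: H2 (1 atm), RhCl(PPh3)3 (5 mol %), toluene/EtOH, rt
Reagents that add atoms: none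
Why: Homogeneous hydrogenation with RhCl(PPh3)3 is governed by alkene substitution, so the disubstituted C5=C6 bond of the cross-conjugated dienone should be saturated while the methyl-bearing C2=C3 bond stays, the same selectivity that turns steroidal 1,4-dien-3-ones into 4-en-3-ones.

Step 3
Reactants: 3 4,4-dimethoxy-2-methylcyclohex-2-en-1-one
Product: 7 4,4-dimethoxy-2-methyl-6-methylidenecyclohex-2-en-1-one, via lithium enolate 4 (not isolated), via Mannich base 5 (not isolated), via methiodide 6 (not isolated)
Conditions: LiN(i-Pr)2, THF, −78 °C; CH2=NMe2+ I−, −78 °C to rt; MeI (excess), rt; aq. NaHCO3/CH2Cl2, rt; product used at once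
Reagents that add atoms: N,N-dimethylmethyleneiminium iodide, C=[N+](C)C.[I-]
Why: Standard α-methylenation of a ketone by Mannich reaction with a preformed iminium salt, N-methylation and Hofmann-type E1cB elimination, regiochemically unambiguous because C5 is the only enolisable position of 3 (the vinylogous position C1 bears no hydrogen).

Step 4
Reactants: 8 propyne; 9 (2E,6E)-farnesyl bromide [(2E,6E)-1-bromo-3,7,11-trimethyldodeca-2,6,10-triene]
Product: 12 (5E,9E)-6,10,14-trimethylpentadeca-5,9,13-trien-1-yne, via 1,3-dilithiopropyne 10 (not isolated), via lithium acetylide 11 (not isolated)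
Conditions: 8 (excess), n-BuLi (2 equiv per 8), TMEDA, Et2O/hexane, −78 to 0 °C; 9, −78 °C to rt; H2O
Reagents that add atoms: none
Why: SN2 alkylation of the propyne dianion by a primary allylic bromide takes place at the propargylic carbanion, the more nucleophilic of the two sites, leaves the acetylide end and both E alkenes untouched and should give the terminal alkyne on protonation.

Step 5
Reactants: 12 (5E,9E)-6,10,14-trimethylpentadeca-5,9,13-trien-1-yne; 7 4,4-dimethoxy-2-methyl-6-methylidenecyclohex-2-en-1-one
Product: 15 racemic 4,4-dimethoxy-2-methyl-6-[(2E,6E,10E)-3,7,11,15-tetramethylhexadeca-2,6,10,14-tetraen-1-yl]cyclohex-2-en-1-one, via alkenylalane 13 (not isolated), via aluminium enolate 14 (not isolated)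
Conditions: 12 (1.2 equiv), AlMe3 (2 equiv), Cp2ZrCl2 (20 mol %), CH2Cl2, 0 °C to rt; solvent and excess AlMe3 removed in vacuo; THF/Et2O, CuBr·SMe2 (10 mol %), slow addition of 7, −78 to −20 °C; sat. aq. NH4Cl
Reagents that add atoms: trimethylaluminium, C[Al](C)C
Why: Zr-catalysed syn-methylalumination (Negishi carboalumination) places CH3 on the internal and AlMe2 on the terminal alkyne carbon of 12, fixing the (E)-C2'=C3' geometry before the coupling; the alkenyl group then passes from aluminium to monovalent copper, the organocopper binds the C5=C1' π bond of 7, adds at C1' to a trivalent copper β-adduct and reductively eliminates with retention of alkene geometry, forming C1'–C2' and the aluminium enolate 14. The closest known reaction types are the copper-catalysed conjugate addition of alkenylalanes to enones and the cuprate addition to α-methylene ketones. No ring is closed. The only new stereocentre, C5, arises without control on protonation of 14, which is intended because it is α to the C4 ketone and is equilibrated and selected in step 6, whereas the new alkene stereounit is controlled by the syn addition. The step needs site selectivity between the two enone units of 7, and the substrate secures it: C1' is an unsubstituted, s-cis-locked terminus that can also be reached through an aluminium-coordinated closed transition state, whereas C2 belongs to an s-trans-locked, α-methylated enone and adjoins the quaternary ketal carbon C1. Alkenyl-over-methyl transfer should follow from the faster migration of sp2 ligands from aluminium to copper once free AlMe3 has been stripped off.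

Step 6
Reactants: 15 racemic 4,4-dimethoxy-2-methyl-6-[(2E,6E,10E)-3,7,11,15-tetramethylhexadeca-2,6,10,14-tetraen-1-yl]cyclohex-2-en-1-one
Product: 16 (1S,6S)-4,4-dimethoxy-2-methyl-6-[(2E,6E,10E)-3,7,11,15-tetramethylhexadeca-2,6,10,14-tetraen-1-yl]cyclohex-2-en-1-ol (OH and side chain cis)
Conditions: H2 (10 atm), RuCl2[(R)-tolbinap][(S,S)-dpen] (1 mol %; tolbinap = 2,2'-bis(di-p-tolylphosphino)-1,1'-binaphthyl, dpen = 1,2-diphenylethane-1,2-diamine), KOt-Bu (20 mol %), i-PrOH/toluene, rt
Reagents that add atoms: none
Why: Noyori asymmetric hydrogenation run as a dynamic kinetic resolution: KOt-Bu interconverts the C5 epimers of 15 through the cross-conjugated enolate faster than the hindered α-methyl enone carbonyl is reduced, the bifunctional Ru–H/N–H catalyst transfers H2 only to C=O (all five C=C bonds are left) on the face that gives (4S), and it should do so fastest on the (5S)-ketone because hydride then approaches anti to the side chain, which sets C4 and C5 together as the cis-(4S,5S) pair.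

Step 7
Reactants: 16 (1S,6S)-4,4-dimethoxy-2-methyl-6-[(2E,6E,10E)-3,7,11,15-tetramethylhexadeca-2,6,10,14-tetraen-1-yl]cyclohex-2-en-1-ol
Product: 17 (4S,5S)-4-hydroxy-3-methyl-5-[(2E,6E,10E)-3,7,11,15-tetramethylhexadeca-2,6,10,14-tetraen-1-yl]cyclohex-2-en-1-one
Conditions: pyridinium p-toluenesulfonate (10 mol %), THF/H2O 4:1, 0 °C to rt
Reagents that add atoms: water, O
Why: Acid-catalysed hydrolysis of the allylic dimethyl ketal through its stabilised oxocarbenium ion is much faster than ionisation of the C4 allylic alcohol or protonation of the trisubstituted alkenes, so the enone should be unmasked without touching C4 or C5, neither of which enolises under these conditions.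

Compound list
1 | 4-methoxy-2-methylphenol | COc1ccc(O)c(C)c1 | starting material
2 | 4,4-dimethoxy-2-methylcyclohexa-2,5-dien-1-one | COC1(OC)C=CC(=O)C(C)=C1 | intermediate
3 | 4,4-dimethoxy-2-methylcyclohex-2-en-1-one | COC1(OC)CCC(=O)C(C)=C1 | intermediate
4 | lithium 4,4-dimethoxy-2-methylcyclohexa-1(6),2-dien-1-olate (kinetic enolate of 3) | [Li]OC1=CCC(OC)(OC)C=C1C | intermediate
5 | racemic 6-[(dimethylamino)methyl]-4,4-dimethoxy-2-methylcyclohex-2-en-1-one | COC1(OC)CC(CN(C)C)C(=O)C(C)=C1 | intermediate
6 | racemic [(5,5-dimethoxy-3-methyl-2-oxocyclohex-3-en-1-yl)methyl]trimethylammonium iodide | COC1(OC)CC(C[N+](C)(C)C)C(=O)C(C)=C1.[I-] | intermediate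
7 | 4,4-dimethoxy-2-methyl-6-methylidenecyclohex-2-en-1-one | COC1(OC)CC(=C)C(=O)C(C)=C1 | intermediate
8 | propyne | CC#C | starting material
9 | (2E,6E)-farnesyl bromide | CC(C)=CCC/C(C)=C/CC/C(C)=C/CBr | starting material
10 | 1,3-dilithiopropyne | [Li]CC#C[Li] | intermediate
11 | lithium acetylide of 12 | CC(C)=CCC/C(C)=C/CC/C(C)=C/CCC#C[Li] | intermediate
12 | (5E,9E)-6,10,14-trimethylpentadeca-5,9,13-trien-1-yne | CC(C)=CCC/C(C)=C/CC/C(C)=C/CCC#C | intermediate
13 | dimethyl[(1E,5E,9E)-2,6,10,14-tetramethylpentadeca-1,5,9,13-tetraen-1-yl]alane | CC(C)=CCC/C(C)=C/CC/C(C)=C/CC/C(C)=C/[Al](C)C | intermediate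
14 | dimethylaluminium enolate of 15 | CC(C)=CCC/C(C)=C/CC/C(C)=C/CC/C(C)=C/CC1=C(O[Al](C)C)C(C)=CC(OC)(OC)C1 | intermediate
15 | racemic 4,4-dimethoxy-2-methyl-6-[(2E,6E,10E)-3,7,11,15-tetramethylhexadeca-2,6,10,14-tetraen-1-yl]cyclohex-2-en-1-one | CC(C)=CCC/C(C)=C/CC/C(C)=C/CC/C(C)=C/CC1CC(OC)(OC)C=C(C)C1=O | intermediate
16 | (1S,6S)-4,4-dimethoxy-2-methyl-6-[(2E,6E,10E)-3,7,11,15-tetramethylhexadeca-2,6,10,14-tetraen-1-yl]cyclohex-2-en-1-ol | CC(C)=CCC/C(C)=C/CC/C(C)=C/CC/C(C)=C/C[C@H]1CC(OC)(OC)C=C(C)[C@H]1O | intermediate
17 | (4S,5S)-4-hydroxy-3-methyl-5-[(2E,6E,10E)-3,7,11,15-tetramethylhexadeca-2,6,10,14-tetraen-1-yl]cyclohex-2-en-1-one | CC(C)=CCC/C(C)=C/CC/C(C)=C/CC/C(C)=C/C[C@H]1CC(=O)C=C(C)[C@H]1O | target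

Total step count: 7. Longest linear sequence: 6 (steps 1, 2, 3, 5, 6, 7).

Steps most likely to fail

Step 5. Four processes could erode the coupling:
- methyl transfer competing with alkenyl transfer;
- ionisation of the allylic ketal by Lewis-acidic aluminium, followed by loss of methanol and aromatisation;
- self-dimerisation of the exocyclic enone;
- Michael oligomerisation of the enone by the product enolate.

The fallback sets out from 12 and keeps the same bond construction, but with an isolable nucleophile that is not Lewis acidic. The alane 13 made as before is quenched with 2-isopropoxy-4,4,5,5-tetramethyl-1,3,2-dioxaborolane to give the (E)-alkenyl pinacol boronate F1, which is purified. It is then added to 7 by a Hayashi–Miyaura reaction ([Rh(cod)Cl]2, KOH, dioxane/H2O, rt). In this reaction an alkenylrhodium species carbometalates C5=C1' and water protonates the oxa-π-allyl rhodium intermediate. The fallback comes back to the route at 15.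

Step 6. Epimerisation at C5 could be too slow relative to reduction, or the facial discrimination of the flanked carbonyl too weak. Either would erode diastereomeric and enantiomeric purity. The fallback sets out from 15 and gives up the dynamic element in favour of catalyst-controlled reduction with separation and recycling. A Corey–Bakshi–Shibata reduction is run with (R)-1-methyl-3,3-diphenyltetrahydro-1H,3H-pyrrolo[1,2-c][1,3,2]oxazaborole (20 mol %) and catecholborane in toluene at −78 °C; catecholborane is inert to the isolated alkenes. It should deliver hydride to the same carbonyl face of both C5 epimers, giving 16 together with the trans-(1S,6R) alcohol F2. The two are separated by chromatography. F2 is returned to racemic 15 in one operation with MnO2 and then DBU. The fallback comes back to the route at 16.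

Step 2. The second alkene could be over-reduced, or methanol could be lost reductively with aromatisation under hydrogen. The fallback sets out from 2 and replaces both the hydrogenation and the strong-base enolisation by a conjugate hydride addition. Copper hydride catalysis ([(PPh3)CuH]6, PhMe2SiH, toluene, 0 °C) should attack the less substituted enone and give the dimethyl(phenyl)silyl dienol ether F3. F3 is aminomethylated directly with N,N-dimethylmethyleneiminium iodide in CH2Cl2. The fallback comes back to the route at 5, which is carried on to 7 as in step 3.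

Further compounds
F1 | step 5 | 2-[(1E,5E,9E)-2,6,10,14-tetramethylpentadeca-1,5,9,13-tetraen-1-yl]-4,4,5,5-tetramethyl-1,3,2-dioxaborolane | CC(C)=CCC/C(C)=C/CC/C(C)=C/CC/C(C)=C/B1OC(C)(C)C(C)(C)O1
F2 | step 6 | (1S,6R)-4,4-dimethoxy-2-methyl-6-[(2E,6E,10E)-3,7,11,15-tetramethylhexadeca-2,6,10,14-tetraen-1-yl]cyclohex-2-en-1-ol | CC(C)=CCC/C(C)=C/CC/C(C)=C/CC/C(C)=C/C[C@@H]1CC(OC)(OC)C=C(C)[C@H]1O
F3 | step 2 | [(4,4-dimethoxy-2-methylcyclohexa-1(6),2-dien-1-yl)oxy]dimethyl(phenyl)silane | C[Si](C)(c1ccccc1)OC1=CCC(OC)(OC)C=C1C
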